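Remark on the chemistry: the (Sa,S,S) antipode of the phosphoramidite ligand is assumed to deliver the (S) ether 15, in line with the usual facial preference of this catalyst family. Should the sense prove opposite, the (Ra,R,R) ligand is used and nothing else changes.

## Analysis of the target

Compound 24 is a (2S)-flavanone: a chroman-4-one (rings A and C) that carries ring B at C2. C2 is the only stereocentre; it is benzylic, bonded to O1 and β to the C4 ketone. It can be lost in two ways: base opens ring C by retro-oxa-Michael reaction to an achiral chalcone, and acid can ionise the C2–O1 bond. Ring A is a 5,7-dihydroxy (phloroglucinol-type) ring. Ring B carries a 4'-methoxy group flanked by a prenyl group at C3' and an (E)-3-hydroxy-3-methylbut-1-enyl group at C5'. The tertiary, allylic and styrenic alcohol ionises or dehydrates in acid, the prenyl alkene is sensitive to acid, electrophiles and oxidants, and the free phenols make the ring-opening easier. The difficulty lies in setting one labile stereocentre and carrying it through ring closure and the completion of ring B, with three different alkenes in the molecule. The strategy rests on ring A: before ring C is closed, the two carbons ortho to O1 (the later C4a and C8) are equivalent, and each is activated by O1 and by the oxygens at C5 and C7. Formation of the C4–C4a bond by electrophilic acylation therefore has only one possible regiochemical outcome.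

## Retrosynthetic reasoning

The two phenols of 24 are freed last, from the bis(silyl) ether 23. Free phenols on ring A would otherwise have to survive acylation, palladium catalysis and base, and buffered fluoride touches nothing else in 23.

The C5'–alkenyl bond of 23 is cut next, giving the aryl iodide 21 and 2-methylbut-3-en-2-ol 22. The cut is made here because the tertiary allylic alcohol is the most acid-sensitive group of the target and its styrenic alkene would interfere with hydroboration and metathesis earlier on. An iodine atom at C5' is inert to all the preceding chemistry. The forward Heck reaction has to give only the E alkene, which the absence of a hydrogen on the carbinol carbon ensures.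

Ring C of 21 is opened at the C4–C4a bond, which leads to the β-aryloxy acid 19. Cutting here, and not at O1–C2, keeps the C2–O1 bond, and with it the stereocentre, intact during ring closure, and it uses the local symmetry of ring A, so no regiochemical question arises. The forward step is an intramolecular Friedel–Crafts acylation through the mixed anhydride 20; it has to be faster than ionisation at C2.

The carboxyl group of 19 is traced back through the primary alcohol 17 to the terminal alkene of the branched allylic ether 15. The vinyl group is thus a masked acid: anti-Markovnikov hydration and oxidation turn it into C3 and C4 without touching C2. The forward hydroboration has to select the monosubstituted alkene over the prenyl group.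

The C2–O1 bond of 15 is cut to give the cinnamyl carbonate 12 and the phenol 14. This is the one stereogenic step of the route: an iridium-catalysed allylic etherification has to give the branched regioisomer and the (S) configuration. The phenol 14 is symmetric, so it does not matter which ortho carbon later becomes C4a.

Phenol 14 comes from phloroglucinol 13 by silylation of two of its three equivalent hydroxyl groups.

Carbonate 12 is taken back through the allylic alcohol 11 and the ester 10 to the aldehyde 8 and triethyl phosphonoacetate 9, which supplies C3 and C4. An E-selective olefination and a 1,2-reduction are all that is required.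

The prenyl group of 8 is cut at its double bond, giving the allyl arene 6 and 2-methylbut-2-ene 7. Compound 6 comes from the phenol 5 by O-methylation. Phenol 5 is the Claisen product of the allyl ether 3, through the dienone 4, and 3 is made from 4-hydroxy-3-iodobenzaldehyde 1 and allyl bromide 2. The iodine in 1 blocks one ortho position, so the allyl group can only end up at the other, and the same iodine later serves as the handle for the Heck reaction.

## Alternatives that were turned down

Alternative 1: The C3=C4 bond is cut, so that ring C would be closed by ring-closing metathesis. The diene A2 carries the vinyl group on C2 and a 1-silyloxyvinyl group on ring A. With the second-generation Grubbs catalyst, (H2IMes)(PCy3)Cl2Ru=CHPh, it would give the cyclic silyl enol ether A1, a masked form of the ketone.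
- For it: the closure is neutral, so the C2–O1 bond is never exposed to acid, and the vinyl group from the allylic etherification is used as it stands. This saves the hydroboration and the oxidation, and on these two points it is stronger than the chosen route.
- Against it: A2 contains two further alkenes on ring B, the prenyl group and the styrenic alkene. The electron-rich 1,1-disubstituted enol ether is a slow metathesis partner that needs heat and high catalyst loading, and under those conditions the ruthenium carbene can also engage the ring B alkenes, truncating the prenyl group or cross-coupling. The allylic etherification would also have to be run on an ortho-acylated, internally hydrogen-bonded phenoxide, which should be slower and less selective than the symmetric phenoxide from 14. A1 still needs hydrolysis and desilylation.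
- Comparison: the chosen route spends two more steps, but its ring closure is indifferent to the other alkenes and ring B is finished afterwards from the iodide.

Alternative 2: Ring A is built onto a preformed ring C. The diazo ketone A4, a 6-(diazoacetyl)-2-aryl-2,3-dihydropyran-4-one, would undergo a photochemical Wolff rearrangement to a vinylketene. This adds the siloxyalkyne A5 to give a cyclobutenone, and electrocyclic ring opening and 6π closure then give the phenol A3.
- For it: the sequence needs no acid, and ring A arrives with the C5 hydroxyl free and the C7 oxygen silylated. On the differentiation of the two phenols it is stronger than the chosen route.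
- Against it: the differentiation is of no use here, because both phenols are free in 24, and ring A is available as 13. A4 needs an enantioselective synthesis of the dihydropyranone followed by introduction of the diazoacetyl group, which is several steps for a sensitive β-alkoxy enone. The styrenic chromophore of ring B absorbs where the diazo ketone is irradiated, so E/Z isomerisation should compete, and the enone itself is photoactive.
- Comparison: the stereocentre would still have to be made beforehand, so nothing is gained in stereocontrol, and the route is longer.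

Alternative 3: The C2–C3 bond is cut. The diazo ketone A7, an aryl diazomethyl ketone with a benzyloxy group in the ortho position, would lose nitrogen on Rh2(PTTL)4, dirhodium tetrakis(N-phthaloyl-tert-leucinate), of the handedness required for the (2S) configuration. The carbene would insert into one of the two enantiotopic benzylic C–H bonds to give the flavanone A6.
- For it: this is the shortest plan; one step forms the C2–C3 bond, ring C and the stereocentre from an achiral ether. On step economy it is clearly stronger than the chosen route.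
- Against it: the carbene has only one acceptor group and is highly electrophilic. The ether oxygen sits 1,5 to the carbene carbon, so a five-membered oxonium ylide followed by a 1,2-shift of the benzyl group competes with the 1,6-insertion. The prenyl and styrenic alkenes invite cyclopropanation, and ring B invites Buchner-type addition. Asymmetric induction for insertions of this carbene class that form six-membered rings cannot be relied on.
- Comparison: the chosen route takes more steps, but each bond-forming step has a single expected outcome, and the stereocentre is set by a catalyst system of wide scope and then not touched again.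

Key step: step 12

## Route

Step 1
Reactants: 1 4-hydroxy-3-iodobenzaldehyde; 2 allyl bromide (3-bromoprop-1-ene)
Product: 3 4-(allyloxy)-3-iodobenzaldehyde
Conditions: K2CO3, DMF, rt
Reagents that add atoms: none
Why: Williamson ether synthesis; the acidic phenol is fully ionised by carbonate and the phenoxide displaces the primary allylic bromide at oxygen.

Step 2
Reactants: 3 4-(allyloxy)-3-iodobenzaldehyde
Product: 5 3-allyl-4-hydroxy-5-iodobenzaldehyde, via allyl cyclohexadienone 4 (not isolated)
Conditions: N,N-diethylaniline, 190 °C, argon, dark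
Reagents that add atoms: none
Why: Aromatic Claisen rearrangement; the [3,3] shift ends productively only at the unsubstituted ortho carbon, where dienone 4 enolises to the phenol, whereas migration to the iodinated carbon gives a dienone that cannot tautomerise and reverts.

Step 3
Reactants: 5 3-allyl-4-hydroxy-5-iodobenzaldehyde
Product: 6 3-allyl-5-iodo-4-methoxybenzaldehyde
Conditions: MeI, K2CO3, DMF, rt
Reagents that add atoms: iodomethane, CI
Why: SN2 O-methylation of a hindered but acidic phenoxide; it fixes the 4'-methoxy group and removes the free phenol before the ruthenium and hydride steps.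

Step 4
Reactants: 6 3-allyl-5-iodo-4-methoxybenzaldehyde; 7 2-methylbut-2-ene
Product: 8 3-iodo-4-methoxy-5-(3-methylbut-2-en-1-yl)benzaldehyde
Conditions: second-generation Grubbs catalyst (H2IMes)(PCy3)Cl2Ru=CHPh (3 mol%), 2-methylbut-2-ene/CH2Cl2, 40 °C
Reagents that add atoms: none
Why: Olefin cross-metathesis; the terminal allyl group exchanges its methylene for the isopropylidene unit of the excess alkene, and the trisubstituted prenyl product is a poor substrate for further metathesis, so the reaction should stop there.

Step 5
Reactants: 8 3-iodo-4-methoxy-5-(3-methylbut-2-en-1-yl)benzaldehyde; 9 triethyl phosphonoacetate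
Product: 10 ethyl (E)-3-[3-iodo-4-methoxy-5-(3-methylbut-2-en-1-yl)phenyl]prop-2-enoate
Conditions: NaH, THF, 0 °C to rt
Reagents that add atoms: none
Why: Horner–Wadsworth–Emmons olefination; the stabilised phosphonate anion gives the E cinnamate and brings in the carbons that become C3 and C4.

Step 6
Reactants: 10 ethyl (E)-3-[3-iodo-4-methoxy-5-(3-methylbut-2-en-1-yl)phenyl]prop-2-enoate
Product: 11 (E)-3-[3-iodo-4-methoxy-5-(3-methylbut-2-en-1-yl)phenyl]prop-2-en-1-ol
Conditions: iBu2AlH (2.5 equiv), CH2Cl2, −78 to 0 °C; aq. potassium sodium tartrate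
Reagents that add atoms: none
Why: 1,2-reduction of the unsaturated ester by the electrophilic aluminium hydride without conjugate reduction; the aryl iodide is inert at this temperature.

Step 7
Reactants: 11 (E)-3-[3-iodo-4-methoxy-5-(3-methylbut-2-en-1-yl)phenyl]prop-2-en-1-ol
Product: 12 methyl (E)-3-[3-iodo-4-methoxy-5-(3-methylbut-2-en-1-yl)phenyl]prop-2-en-1-yl carbonate
Conditions: ClCO2Me, pyridine, CH2Cl2, 0 °C
Reagents that add atoms: methyl chloroformate, COC(=O)Cl
Why: Acylation of the primary allylic alcohol; the methyl carbonate is the leaving group required for ionisation by the iridium catalyst.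

Step 8
Reactants: 13 phloroglucinol (benzene-1,3,5-triol)
Product: 14 3,5-bis(triisopropylsilyloxy)phenol
Conditions: iPr3SiCl (2.0 equiv), imidazole, DMF, 0 °C to rt; chromatography
Reagents that add atoms: chlorotriisopropylsilane, CC(C)[Si](Cl)(C(C)C)C(C)C
Why: Statistical silylation of three equivalent hydroxyl groups; the bis(silyl) ether should be the main component at two equivalents and is separable from the mono- and tris-silylated material, which can be recycled.

Step 9
Reactants: 12 methyl (E)-3-[3-iodo-4-methoxy-5-(3-methylbut-2-en-1-yl)phenyl]prop-2-en-1-yl carbonate; 14 3,5-bis(triisopropylsilyloxy)phenol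
Product: 15 (S)-1-[3,5-bis(triisopropylsilyloxy)phenoxy]-1-[3-iodo-4-methoxy-5-(3-methylbut-2-en-1-yl)phenyl]prop-2-ene
Conditions: 14, n-BuLi, THF, 0 °C; then 12, [Ir(cod)Cl]2 (2 mol%), (Sa,S,S)-O,O'-(1,1'-binaphthalene-2,2'-diyl) N,N-bis(1-phenylethyl)phosphoramidite (4 mol%, catalyst pre-formed with n-PrNH2), THF, rt to 40 °C
Reagents that add atoms: none
Why: Iridium-catalysed asymmetric allylic etherification; the carbonate ionises to an allyl–iridium complex on the cyclometalated catalyst and the lithium aryloxide attacks the aryl-substituted terminus anti to the metal, giving the branched ether. The chiral ligand fixes which face of the allyl unit is bound and so sets C2 as (S); the two silyloxy groups shield the ring carbons of the phenoxide, which favours attack through oxygen.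

Step 10
Reactants: 15 (S)-1-[3,5-bis(triisopropylsilyloxy)phenoxy]-1-[3-iodo-4-methoxy-5-(3-methylbut-2-en-1-yl)phenyl]prop-2-ene
Product: 17 (S)-3-[3,5-bis(triisopropylsilyloxy)phenoxy]-3-[3-iodo-4-methoxy-5-(3-methylbut-2-en-1-yl)phenyl]propan-1-ol, via B-alkyl-9-BBN adduct 16 (not isolated)
Conditions: 9-BBN (1.3 equiv), THF, 0 °C to rt; then NaBO3·4H2O, H2O, rt
Reagents that add atoms: sodium perborate (used as NaBO3·4H2O), [Na+].[O-]OB=O
Why: Anti-Markovnikov hydroboration–oxidation; 9-BBN reacts with the monosubstituted alkene far faster than with the trisubstituted prenyl group and places boron on the terminal carbon, away from the aryloxy group. Perborate oxidises the C–B bond at a mild pH that should spare the aryl silyl ethers; C2 is not involved.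

Step 11
Reactants: 17 (S)-3-[3,5-bis(triisopropylsilyloxy)phenoxy]-3-[3-iodo-4-methoxy-5-(3-methylbut-2-en-1-yl)phenyl]propan-1-ol
Product: 19 (S)-3-[3,5-bis(triisopropylsilyloxy)phenoxy]-3-[3-iodo-4-methoxy-5-(3-methylbut-2-en-1-yl)phenyl]propanoic acid, via β-aryloxy aldehyde 18 (not isolated)
Conditions: TEMPO (0.2 equiv), PhI(OAc)2 (2.5 equiv), MeCN/CH2Cl2/H2O, rt
Reagents that add atoms: water, O
Why: Oxoammonium-mediated oxidation of the primary alcohol to aldehyde 18, whose hydrate is oxidised further to the acid. The medium is weakly acidic, so β-elimination of the aryloxide from 18 is not expected, and alkenes, aryl ethers and the aryl iodide are not attacked.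

Step 12
Reactants: 19 (S)-3-[3,5-bis(triisopropylsilyloxy)phenoxy]-3-[3-iodo-4-methoxy-5-(3-methylbut-2-en-1-yl)phenyl]propanoic acid
Product: 21 (S)-5'-iodo-4'-methoxy-3'-(3-methylbut-2-en-1-yl)-5,7-bis(triisopropylsilyloxy)flavanone, via mixed trifluoroacetic anhydride 20 (not isolated)
Conditions: (CF3CO)2O (1.5 equiv), 2,6-di-tert-butylpyridine (3 equiv), CH2Cl2, −20 to 0 °C
Reagents that add atoms: none
Why: Acid 19 and (CF3CO)2O give the mixed anhydride 20, whose alkanoyl carbon (or the acylium ion in equilibrium with it) is attacked by the ring A carbon that is ortho to O1, ortho to one silyloxy group and para to the other; loss of a proton from the arenium ion to the pyridine base restores the arene and completes the C4–C4a bond. The closest known reaction type is the intramolecular Friedel–Crafts acylation of 3-aryloxypropanoic acids to chroman-4-ones through trifluoroacetyl mixed anhydrides. Ring C closes in a 6-exo-trig mode at the acyl carbon (6-exo-dig if a free acylium ion is the electrophile) and is fused to ring A. No stereocentre is formed; C2, set in step 9, stays (S) as long as the C2–O1 bond does not ionise. Regioselectivity needs no control, because the two carbons ortho to O1 are equivalent and the carbon between the two silyloxy groups cannot reach the acyl carbon. What the step needs is chemoselectivity: acylation of ring A has to be faster than ionisation at C2, protonation of the prenyl alkene and attack on ring B, which would give an indanone. This is secured by the threefold oxygen activation of ring A, by the low donor power of ring B (its methoxy group is forced out of the ring plane by the flanking iodine and prenyl groups, and iodine withdraws inductively), and by the hindered pyridine, which takes up CF3CO2H without attacking the anhydride. The new ketone deactivates ring A, so a second acylation is not expected.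

Step 13
Reactants: 21 (S)-5'-iodo-4'-methoxy-3'-(3-methylbut-2-en-1-yl)-5,7-bis(triisopropylsilyloxy)flavanone; 22 2-methylbut-3-en-2-ol
Product: 23 (S)-3'-[(E)-3-hydroxy-3-methylbut-1-en-1-yl]-4'-methoxy-5'-(3-methylbut-2-en-1-yl)-5,7-bis(triisopropylsilyloxy)flavanone
Conditions: Pd(OAc)2 (10 mol%), Bu4NCl, NaHCO3, DMF, 50 °C
Reagents that add atoms: none
Why: Heck reaction; the aryl iodide adds oxidatively to zerovalent palladium, the aryl group is delivered to the unsubstituted alkene terminus, and β-hydride elimination can occur only towards the benzylic carbon because the carbinol carbon bears no hydrogen, which gives the E styrene. The ligand-free, phase-transfer conditions with a weak base at moderate temperature are chosen to avoid enolisation and opening of ring C.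

Step 14
Reactants: 23 (S)-3'-[(E)-3-hydroxy-3-methylbut-1-en-1-yl]-4'-methoxy-5'-(3-methylbut-2-en-1-yl)-5,7-bis(triisopropylsilyloxy)flavanone
Product: 24 (2S)-5,7-dihydroxy-2-[3-[(E)-3-hydroxy-3-methylbut-1-en-1-yl]-4-methoxy-5-(3-methylbut-2-en-1-yl)phenyl]chroman-4-one
Conditions: Bu4NF (2.5 equiv), AcOH (3 equiv), THF, 0 °C
Reagents that add atoms: none
Why: Fluoride cleaves the two aryl O–Si bonds; acetic acid protonates the phenoxides as they form, so the medium stays too weakly basic to open ring C, and too weakly acidic to ionise the tertiary allylic alcohol.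

## Compound list

1 | 4-hydroxy-3-iodobenzaldehyde | O=Cc1ccc(O)c(I)c1 | starting material
2 | allyl bromide | C=CCBr | starting material
3 | 4-(allyloxy)-3-iodobenzaldehyde | O=Cc1ccc(OCC=C)c(I)c1 | intermediate
4 | 3-allyl-5-iodo-4-oxocyclohexa-1,5-diene-1-carbaldehyde (racemic Claisen dienone) | O=CC1=CC(CC=C)C(=O)C(I)=C1 | intermediate
5 | 3-allyl-4-hydroxy-5-iodobenzaldehyde | O=Cc1cc(CC=C)c(O)c(I)c1 | intermediate
6 | 3-allyl-5-iodo-4-methoxybenzaldehyde | O=Cc1cc(CC=C)c(OC)c(I)c1 | intermediate
7 | 2-methylbut-2-ene | CC=C(C)C | starting material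
8 | 3-iodo-4-methoxy-5-(3-methylbut-2-en-1-yl)benzaldehyde | O=Cc1cc(CC=C(C)C)c(OC)c(I)c1 | intermediate
9 | triethyl phosphonoacetate | CCOC(=O)CP(=O)(OCC)OCC | starting material
10 | ethyl (E)-3-[3-iodo-4-methoxy-5-(3-methylbut-2-en-1-yl)phenyl]prop-2-enoate | CCOC(=O)/C=C/c1cc(CC=C(C)C)c(OC)c(I)c1 | intermediate
11 | (E)-3-[3-iodo-4-methoxy-5-(3-methylbut-2-en-1-yl)phenyl]prop-2-en-1-ol | OC/C=C/c1cc(CC=C(C)C)c(OC)c(I)c1 | intermediate
12 | methyl (E)-3-[3-iodo-4-methoxy-5-(3-methylbut-2-en-1-yl)phenyl]prop-2-en-1-yl carbonate | COC(=O)OC/C=C/c1cc(CC=C(C)C)c(OC)c(I)c1 | intermediate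
13 | phloroglucinol | Oc1cc(O)cc(O)c1 | starting material
14 | 3,5-bis(triisopropylsilyloxy)phenol | Oc1cc(O[Si](C(C)C)(C(C)C)C(C)C)cc(O[Si](C(C)C)(C(C)C)C(C)C)c1 | intermediate
15 | (S)-1-[3,5-bis(triisopropylsilyloxy)phenoxy]-1-[3-iodo-4-methoxy-5-(3-methylbut-2-en-1-yl)phenyl]prop-2-ene | C=C[C@@H](c1cc(CC=C(C)C)c(OC)c(I)c1)Oc1cc(O[Si](C(C)C)(C(C)C)C(C)C)cc(O[Si](C(C)C)(C(C)C)C(C)C)c1 | intermediate
16 | 9-[(S)-3-[3,5-bis(triisopropylsilyloxy)phenoxy]-3-[3-iodo-4-methoxy-5-(3-methylbut-2-en-1-yl)phenyl]propyl]-9-borabicyclo[3.3.1]nonane | C1CCC2CCCC1B2CC[C@@H](c1cc(CC=C(C)C)c(OC)c(I)c1)Oc1cc(O[Si](C(C)C)(C(C)C)C(C)C)cc(O[Si](C(C)C)(C(C)C)C(C)C)c1 | intermediate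
17 | (S)-3-[3,5-bis(triisopropylsilyloxy)phenoxy]-3-[3-iodo-4-methoxy-5-(3-methylbut-2-en-1-yl)phenyl]propan-1-ol | OCC[C@@H](c1cc(CC=C(C)C)c(OC)c(I)c1)Oc1cc(O[Si](C(C)C)(C(C)C)C(C)C)cc(O[Si](C(C)C)(C(C)C)C(C)C)c1 | intermediate
18 | (S)-3-[3,5-bis(triisopropylsilyloxy)phenoxy]-3-[3-iodo-4-methoxy-5-(3-methylbut-2-en-1-yl)phenyl]propanal | O=CC[C@@H](c1cc(CC=C(C)C)c(OC)c(I)c1)Oc1cc(O[Si](C(C)C)(C(C)C)C(C)C)cc(O[Si](C(C)C)(C(C)C)C(C)C)c1 | intermediate
19 | (S)-3-[3,5-bis(triisopropylsilyloxy)phenoxy]-3-[3-iodo-4-methoxy-5-(3-methylbut-2-en-1-yl)phenyl]propanoic acid | OC(=O)C[C@@H](c1cc(CC=C(C)C)c(OC)c(I)c1)Oc1cc(O[Si](C(C)C)(C(C)C)C(C)C)cc(O[Si](C(C)C)(C(C)C)C(C)C)c1 | intermediate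
20 | mixed anhydride of 19 with trifluoroacetic acid | O=C(OC(=O)C[C@@H](c1cc(CC=C(C)C)c(OC)c(I)c1)Oc1cc(O[Si](C(C)C)(C(C)C)C(C)C)cc(O[Si](C(C)C)(C(C)C)C(C)C)c1)C(F)(F)F | intermediate
21 | (S)-5'-iodo-4'-methoxy-3'-(3-methylbut-2-en-1-yl)-5,7-bis(triisopropylsilyloxy)flavanone | O=C1C[C@@H](c2cc(CC=C(C)C)c(OC)c(I)c2)Oc2cc(O[Si](C(C)C)(C(C)C)C(C)C)cc(O[Si](C(C)C)(C(C)C)C(C)C)c12 | intermediate
22 | 2-methylbut-3-en-2-ol | C=CC(C)(C)O | starting material
23 | (S)-3'-[(E)-3-hydroxy-3-methylbut-1-en-1-yl]-4'-methoxy-5'-(3-methylbut-2-en-1-yl)-5,7-bis(triisopropylsilyloxy)flavanone | O=C1C[C@@H](c2cc(CC=C(C)C)c(OC)c(/C=C/C(C)(C)O)c2)Oc2cc(O[Si](C(C)C)(C(C)C)C(C)C)cc(O[Si](C(C)C)(C(C)C)C(C)C)c12 | intermediate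
24 | (2S)-5,7-dihydroxy-2-[3-[(E)-3-hydroxy-3-methylbut-1-en-1-yl]-4-methoxy-5-(3-methylbut-2-en-1-yl)phenyl]chroman-4-one | COc1c(/C=C/C(C)(C)O)cc([C@@H]2CC(=O)c3c(O)cc(O)cc3O2)cc1CC=C(C)C | target

## Step count and risk

Total step count: 14. Longest linear sequence: 13 steps (steps 1 to 7 and 9 to 14, from 1 to 24); step 8 is a one-step side branch from 13.

**Step 12 (key step).** The most likely failure is ionisation of the C2–O1 bond under the acidic activation, which would lead to loss of configuration, elimination or C-alkylation of ring A. Sluggish acylation is also possible, because the reacting carbon lies next to a bulky silyloxy group. The fallback changes the electrophile to one generated and consumed under base. Acid 19 is condensed with dimethylamine (carbodiimide coupling) to the N,N-dimethylamide F1. Amide F1 is activated with (CF3SO2)2O and 2-chloropyridine in CH2Cl2 at low temperature, so that ring A attacks the activated amide in a Vilsmeier–Haack-type closure to the cyclic iminium triflate F2. Aqueous NaHCO3 then hydrolyses F2 to the ketone, and the route is rejoined at 21.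

**Step 9.** The risks are incomplete branched selectivity, insufficient facial control for this tetrasubstituted aryl group, or partial re-ionisation of the product ether on the catalyst, each of which would lower the enantiomeric purity carried to the end. The fallback sets the stereocentre by oxygen transfer and introduces the aryl ether by inversion.
- Allylic alcohol 11 is subjected to Sharpless asymmetric epoxidation (Ti(OiPr)4, L-(+)-diethyl tartrate, t-BuOOH) to give the (2S,3S)-epoxy alcohol F3.
- NaAlH2(OCH2CH2OMe)2 opens F3 at C2 to the (R)-1-arylpropane-1,3-diol F4.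
- Pivaloyl chloride and pyridine acylate the primary hydroxyl group selectively, giving the pivalate F5.
- A Mitsunobu reaction of F5 with phenol 14 (PPh3, diisopropyl azodicarboxylate) inverts the benzylic centre and gives the (S)-aryl ether pivalate F6.
- iBu2AlH removes the pivaloyl group, and the route is rejoined at 17.

**Step 13.** The concern is base-induced enolisation and retro-oxa-Michael opening of ring C during the Heck reaction, which would erode the configuration at C2, together with partial loss of the peri silyl ether. The fallback is a base-free Stille coupling. The stannane (E)-2-methyl-4-(tributylstannyl)but-3-en-2-ol F7, made from 2-methylbut-3-yn-2-ol and Bu3SnH under radical conditions, is coupled with iodide 21 using Pd2(dba)3, AsPh3 and CuI in DMF near room temperature. The route is rejoined at 23.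

**Step 2.** At 190 °C, deiodination or decomposition of the iodo aldehyde may compete with the rearrangement. The fallback lowers the Claisen temperature by using a tertiary allyl ether.
- Phenol 1 is alkylated with 3-chloro-3-methylbut-1-yne (CuCl2 catalyst, DBU, MeCN, 0 °C) to the propargyl ether 3-iodo-4-[(2-methylbut-3-yn-2-yl)oxy]benzaldehyde F8.
- Semihydrogenation over Pd/CaCO3 poisoned with Pb(OAc)2 and quinoline gives 3-iodo-4-[(2-methylbut-3-en-2-yl)oxy]benzaldehyde F9.
- F9 rearranges in xylene at about 130 °C directly to the prenyl phenol 4-hydroxy-3-iodo-5-(3-methylbut-2-en-1-yl)benzaldehyde F10.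
- Methylation with MeI and K2CO3 rejoins the route at 8, replacing steps 1 to 4.

**Step 14.** Phenoxide formation during desilylation could open ring C and racemise C2, and a more acidic fluoride source is excluded by the tertiary allylic alcohol. The fallback reverses the order of the last two steps. Iodide 21 is desilylated with HF·pyridine in THF/pyridine, which is safe because no allylic alcohol is present yet, to give (S)-5,7-dihydroxy-5'-iodo-4'-methoxy-3'-(3-methylbut-2-en-1-yl)flavanone F11. Base-free Stille coupling of F11 with the stannane F7 then gives 24 directly.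

## Further compounds

F1 | step 12 | (S)-3-[3,5-bis(triisopropylsilyloxy)phenoxy]-3-[3-iodo-4-methoxy-5-(3-methylbut-2-en-1-yl)phenyl]-N,N-dimethylpropanamide | CN(C)C(=O)C[C@@H](c1cc(CC=C(C)C)c(OC)c(I)c1)Oc1cc(O[Si](C(C)C)(C(C)C)C(C)C)cc(O[Si](C(C)C)(C(C)C)C(C)C)c1
F2 | step 12 | (S)-N-[2-[3-iodo-4-methoxy-5-(3-methylbut-2-en-1-yl)phenyl]-5,7-bis(triisopropylsilyloxy)chroman-4-ylidene]-N-methylmethanaminium trifluoromethanesulfonate | C[N+](C)=C1C[C@@H](c2cc(CC=C(C)C)c(OC)c(I)c2)Oc2cc(O[Si](C(C)C)(C(C)C)C(C)C)cc(O[Si](C(C)C)(C(C)C)C(C)C)c12.[O-]S(=O)(=O)C(F)(F)F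
F3 | step 9 | [(2S,3S)-3-[3-iodo-4-methoxy-5-(3-methylbut-2-en-1-yl)phenyl]oxiran-2-yl]methanol | OC[C@@H]1O[C@H]1c1cc(CC=C(C)C)c(OC)c(I)c1
F4 | step 9 | (R)-1-[3-iodo-4-methoxy-5-(3-methylbut-2-en-1-yl)phenyl]propane-1,3-diol | OCC[C@@H](O)c1cc(CC=C(C)C)c(OC)c(I)c1
F5 | step 9 | (R)-3-hydroxy-3-[3-iodo-4-methoxy-5-(3-methylbut-2-en-1-yl)phenyl]propyl pivalate | CC(C)(C)C(=O)OCC[C@@H](O)c1cc(CC=C(C)C)c(OC)c(I)c1
F6 | step 9 | (S)-3-[3,5-bis(triisopropylsilyloxy)phenoxy]-3-[3-iodo-4-methoxy-5-(3-methylbut-2-en-1-yl)phenyl]propyl pivalate | CC(C)(C)C(=O)OCC[C@@H](c1cc(CC=C(C)C)c(OC)c(I)c1)Oc1cc(O[Si](C(C)C)(C(C)C)C(C)C)cc(O[Si](C(C)C)(C(C)C)C(C)C)c1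
F7 | step 13 | (E)-2-methyl-4-(tributylstannyl)but-3-en-2-ol | CCCC[Sn](CCCC)(CCCC)/C=C/C(C)(C)O
F8 | step 2 | 3-iodo-4-[(2-methylbut-3-yn-2-yl)oxy]benzaldehyde | O=Cc1ccc(OC(C)(C)C#C)c(I)c1
F9 | step 2 | 3-iodo-4-[(2-methylbut-3-en-2-yl)oxy]benzaldehyde | O=Cc1ccc(OC(C)(C)C=C)c(I)c1
F10 | step 2 | 4-hydroxy-3-iodo-5-(3-methylbut-2-en-1-yl)benzaldehyde | O=Cc1cc(CC=C(C)C)c(O)c(I)c1
F11 | step 14 | (S)-5,7-dihydroxy-5'-iodo-4'-methoxy-3'-(3-methylbut-2-en-1-yl)flavanone | O=C1C[C@@H](c2cc(CC=C(C)C)c(OC)c(I)c2)Oc2cc(O)cc(O)c12
A1 | alternative 1 | (S)-4-(tert-butyldimethylsilyloxy)-2-[3-[(E)-3-(tert-butyldimethylsilyloxy)-3-methylbut-1-en-1-yl]-4-methoxy-5-(3-methylbut-2-en-1-yl)phenyl]-5,7-bis(triisopropylsilyloxy)-2H-chromene | CC(C)(C)[Si](C)(C)OC1=C[C@@H](c2cc(CC=C(C)C)c(OC)c(/C=C/C(C)(C)O[Si](C)(C)C(C)(C)C)c2)Oc2cc(O[Si](C(C)C)(C(C)C)C(C)C)cc(O[Si](C(C)C)(C(C)C)C(C)C)c12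
A2 | alternative 1 | (S)-1-aryl-1-[2-[1-(tert-butyldimethylsilyloxy)vinyl]-3,5-bis(triisopropylsilyloxy)phenoxy]prop-2-ene, aryl being the complete silylated ring B | C=C[C@@H](c1cc(CC=C(C)C)c(OC)c(/C=C/C(C)(C)O[Si](C)(C)C(C)(C)C)c1)Oc1cc(O[Si](C(C)C)(C(C)C)C(C)C)cc(O[Si](C(C)C)(C(C)C)C(C)C)c1C(=C)O[Si](C)(C)C(C)(C)C
A3 | alternative 2 | (S)-5-hydroxy-2-[4-methoxy-3-(3-methylbut-2-en-1-yl)-5-[(E)-3-methyl-3-(triethylsilyloxy)but-1-en-1-yl]phenyl]-7-(triisopropylsilyloxy)chroman-4-one | O=C1C[C@@H](c2cc(CC=C(C)C)c(OC)c(/C=C/C(C)(C)O[Si](CC)(CC)CC)c2)Oc2cc(O[Si](C(C)C)(C(C)C)C(C)C)cc(O)c12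
A4 | alternative 2 | (S)-6-(2-diazoacetyl)-2-[4-methoxy-3-(3-methylbut-2-en-1-yl)-5-[(E)-3-methyl-3-(triethylsilyloxy)but-1-en-1-yl]phenyl]-2,3-dihydro-4H-pyran-4-one | [N-]=[N+]=CC(=O)C1=CC(=O)C[C@@H](c2cc(CC=C(C)C)c(OC)c(/C=C/C(C)(C)O[Si](CC)(CC)CC)c2)O1
A5 | alternative 2 | (triisopropylsilyloxy)ethyne | C#CO[Si](C(C)C)(C(C)C)C(C)C
A6 | alternative 3 | (S)-2-[4-methoxy-3-(3-methylbut-2-en-1-yl)-5-[(E)-3-methyl-3-(triethylsilyloxy)but-1-en-1-yl]phenyl]-5,7-bis(triisopropylsilyloxy)chroman-4-one | O=C1C[C@@H](c2cc(CC=C(C)C)c(OC)c(/C=C/C(C)(C)O[Si](CC)(CC)CC)c2)Oc2cc(O[Si](C(C)C)(C(C)C)C(C)C)cc(O[Si](C(C)C)(C(C)C)C(C)C)c12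
A7 | alternative 3 | 2-diazo-1-[2-[[4-methoxy-3-(3-methylbut-2-en-1-yl)-5-[(E)-3-methyl-3-(triethylsilyloxy)but-1-en-1-yl]phenyl]methoxy]-4,6-bis(triisopropylsilyloxy)phenyl]ethan-1-one | [N-]=[N+]=CC(=O)c1c(OCc2cc(CC=C(C)C)c(OC)c(/C=C/C(C)(C)O[Si](CC)(CC)CC)c2)cc(O[Si](C(C)C)(C(C)C)C(C)C)cc1O[Si](C(C)C)(C(C)C)C(C)C
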